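## The problem

The target 12 is a single, fully substituted cyclohexene. C1=C2 is a trisubstituted alkene whose C1 carries the exocyclic carbon C7 (as CH2OBz), and C3, C4, C5 and C6 are four contiguous oxygen-bearing stereocentres, (3R,4S,5R,6S). With the ring drawn flat, the hydroxyls on C3 and C6 lie on one face and the C4 hydroxyl and C5 benzoate on the other. C3/C6 are therefore cis across the alkene, and C4/C5 are a cis pair that is trans to both neighbours. Once C3 and C6 are in place they can send a cis addition at a C4=C5 alkene to the opposite face, so these two centres can control the other two and only their absolute configuration has to come from outside. Five oxygens must be told apart: benzoates belong on the primary O7 and the secondary O5 only, while O3, O4 and O6 stay free, and O4 and O5 differ only in their neighbours and in their axial or equatorial position. The compound is fragile: benzoates migrate to neighbouring hydroxyls under base, the allylic C–O bonds at C3, C6 and C7 can ionise in strong acid, and the ring is a few eliminations away from an arene. The feature that opens the shortest route is the pattern C6(O)–C1(C7)=C2–C3(O) with the two oxygens cis: with a C4=C5 double bond added, the ring is the Diels–Alder adduct of an (E,E)-1,4-dioxygenated butadiene (C3 to C6) and a propiolate (C7, C1, C2).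

## Retrosynthesis

**C5 benzoate.** The last bond made is the acyl C–O bond at O5: 12 is cut to the tetraol monobenzoate 9 and trimethyl orthobenzoate 10. The cut is placed last, after the O7 acylation, so that the secondary benzoate, the group most apt to migrate, does not have to survive another step. The neighbouring choice, acylating a precursor with O3, O4 and O6 protected, would need three protections orthogonal to benzoate and their removal. The forward reaction must find O5 among four secondary hydroxyls. Only the cis pair O4/O5 can close an unstrained five-membered cyclic orthoester (11, formed in the flask), and acid opening of such an orthoester places the ester on the axial oxygen. That oxygen is O5 if C6–OH stands pseudoaxial to avoid allylic strain with the C1 substituent.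

**O4/O5 acetonide and C7 benzoate.** 9 is traced back at O4 and O5 to the acetonide 8, and 8 is cut at the O7 acyl bond to the triol 6 and benzoyl chloride 7. The acetonide earns its two steps: in 6 only O3, O6 and O7 are free and O7 is the only primary one, so one equivalent of 7 should suffice, whereas without it five hydroxyls would compete. 6 has no ester and no aromatic ring. The forward steps ask only for primary-over-secondary selectivity and for an acid that removes an isopropylidene acetal without harming an allylic benzoate.

**Oxidation level and acetates.** 6 is traced back, without cutting a skeletal bond, to 5, in which C7 is a methyl ester and O3 and O6 are acetates. These are the forms in which the atoms leave the cycloaddition, and one excess of a hydride reagent should convert all three groups in a single operation. Carrying C7 as a protected alcohol from the start is not an option, because an unactivated propargyl derivative is not a dienophile.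

**C4–O and C5–O bonds.** 5 is cut at its acetal to the diol 4, and 4 at both diol C–O bonds to the 1,4-diene 3. Introducing O4 and O5 after the ring exists, and not with the diene, lets C3 and C6 set C4 and C5: cis-dihydroxylation should take the C4=C5 alkene from the face opposite the two acetates. 3 has two stereocentres in place of four. The forward reaction must choose C4=C5 over the ester-conjugated C1=C2 and must be gentle, because 3 is one loss of acetic acid away from an arene.

**C2–C3 and C1–C6 bonds.** 3 is cut across the ring to (1E,3E)-1,4-diacetoxybutadiene 1 and methyl propiolate 2. No other cut removes as much: the ring, two ring bonds and both remaining stereocentres go in one step, C7 arrives on C1 at an oxidation level that activates the dienophile, and both precursors are achiral and commercial. Cuts of a single ring bond (an aldol closing C2–C3, a metathesis across C1=C2) would start from chiral-pool chains many steps long. The forward reaction must proceed at a temperature the product survives and must be enantioselective; the cis relation of C3 and C6 follows from the diene geometry.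

## Roads not taken

**Alternative 1:** Ferrier carbocyclisation of a sugar enol ether. The cut is the C2–C3 bond. L-Mannose A1 would be elaborated to the 6-deoxyhex-5-enopyranoside A2, with 4-methoxybenzyl ethers on the oxygens that become O4 and O6 and a benzoate on the one that becomes O5. Catalytic Hg(OCOCF3)2 in aqueous acetone would hydroxymercurate the enol ether; opening of the hemiacetal and intramolecular aldol attack of C2 on C3 would close the ring to the β-hydroxy ketone A3 from either anomer of A2.
- Merits: the reaction type is well established, C4, C5 and C6 come from the sugar, and O5 is distinguished from O4 and O6 by ordinary carbohydrate protecting-group chemistry before the ring exists. In that last respect this road is better than the chosen plan, which leaves the distinction to a late orthoester opening.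
- Weak points: A1 is the unnatural, costly enantiomer, and reaching A2 would take on the order of eight to ten steps. A3 lacks C7 and the C1=C2 alkene; they must be installed at a ketone whose β-oxygen (O3) is lost by elimination under most basic enolisations, next to a base-labile benzoate. A divalent mercury salt is an added burden.
- Comparison: against the better oxygen differentiation, the chosen plan sets a sequence less than half as long, a dienophile that brings C7 and the alkene with it, and cheap achiral starting materials.

**Alternative 2:** Singlet-oxygen cycloaddition to a shikimate-derived diene. The cuts are the C3–O and C6–O bonds. (−)-Shikimic acid A4 already holds C7, C1 and the O4/O5 pair in the right absolute configuration. Esterification, acetonide formation, dehydration, reduction and benzoylation would give the diene A5 (C6=C1–C2=C3). Singlet oxygen (O2, light, tetraphenylporphyrin) would add across C3 and C6 from the face opposite the acetonide to the endoperoxide A6, and reduction of the O–O bond would give 8, the compound the chosen route reaches in step 5. The last two steps would be shared.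
- Merits: every step is of a known type, absolute configuration comes from the chiral pool, and the cis relation of O3 and O6 and their trans relation to the acetonide come from a cycloaddition with a clear facial bias. On reliability this road is at least the equal of the chosen one and probably better.
- Weak points: about nine to ten steps against seven. A5 is a cyclohexa-1,3-diene flanked by allylic C–O bonds, prone to aromatise and to dimerise. Singlet oxygen can also react in the ene mode at the C7 methylene. A6 is base-sensitive (Kornblum–DeLaMare rearrangement). The O4/O5 distinction is solved no better than in the chosen plan.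
- Comparison: the chosen plan sets against it brevity, independence of a chiral-pool acid and access to either enantiomer through the choice of catalyst. Its unproven step is the first one, where failure costs least.

**Alternative 3:** Silver-promoted ring expansion of a gem-dibromocyclopropane. Here C2 is an inserted carbon: the cut takes C2 out of the ring and leaves the cyclopentene A7, whose alkene carbons are C1 and C3. Dibromocarbene addition would give the 6,6-dibromobicyclo[3.1.0]hexane A8 (drawn with the cyclopropane anti to the acetonide; these two configurations are lost on opening). AgClO4 in aqueous acetone would ionise the bromide syn to the five-membered ring with disrotatory opening of the C1–C3 bond, the positive charge being shared by C1 and C3, and water would add at C3 opposite the acetonide to give the bromo-alcohol A9.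
- Merits: ring expansion and C3 oxygenation in one step, no arene-prone diene on the way, absolute configuration from the chiral pool, and a key step with closer precedent than the chosen one.
- Weak points: water can add at either end of the allylic system, and capture at the tertiary end C1 would give the wrong constitution. The bromine on C2 is unwanted and costs a reduction. Carbene addition to a hindered, oxygen-flanked trisubstituted alkene is slow. A7, with three oxygenated stereocentres, needs a long sequence of its own. After A9, two silyl ethers must be exchanged before the O5 problem is even reached.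
- Comparison: apart from the precedent of its key step, this road offers nothing the chosen plan lacks; it is clearly longer and its regiochemistry is less certain.

Key step: step 1

Conventions and assumptions:
- Ring locants in all names follow the target (C1 carries C7, C2 is the alkene CH, C3 to C6 follow round the ring).
- The oxazaborolidine of step 1 is a commercial catalyst (also made from α,α-diphenylprolinol and tri-o-tolylboroxine) and carries no compound number.
- The sense of induction for an alkynoate on this catalyst cannot be read from the enoate model (no α-hydrogen for a second contact), so the enantiomer of the catalyst that delivers 3 is fixed in a test run and the route is written for it; the two enantiomers are equally available.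

Step 1
Reactants: 1 (1E,3E)-buta-1,3-diene-1,4-diyl diacetate; 2 methyl propiolate
Product: 3 methyl (3S,6R)-3,6-diacetoxycyclohexa-1,4-diene-1-carboxylate
Conditions: 2 (2 equiv), 3,3-diphenyl-1-(o-tolyl)tetrahydro-1H,3H-pyrrolo[1,2-c][1,3,2]oxazaborole (20 mol%, enantiomer giving (3S,6R)-3), Tf2NH (16 mol%), CH2Cl2, −78 → −20 °C; pH 7 NaH2PO4/Na2HPO4 buffer at −78 °C; crude 3 used at once
Reagents that add atoms: none
Why: Proposed new method: the N-protonated oxazaborolidine, a cationic boron Lewis acid, binds the ester carbonyl of 2, lowers the LUMO of the alkyne π system conjugated with it and lets diene 1 add in a concerted, suprafacial [4+2] Diels–Alder reaction that forms C2–C3 and C1–C6 together; the closest known reaction types are the thermal Diels–Alder reaction of 1,4-diacyloxybutadienes with acetylenic esters and the enantioselective Diels–Alder reactions of acetylenic aldehydes and ketones under chiral cationic boron Lewis acids, while this pairing of an alkynoate with a 1,4-diacyloxy diene under such a catalyst is not established. The six-membered carbocycle closes by intermolecular cycloaddition, both ring bonds in one step, and emerges as a cyclohexa-1,4-diene. The cis relation of the new stereocentres C3 and C6 follows from suprafacial addition to the E,E diene and needs no outside control. Their absolute configuration is set by the catalyst, which has to do two things at once: leave one face of the bound ester plane open and hold the diene backbone in one orientation relative to the coordinated carbonyl, because on a given face the two orientations lead to opposite enantiomers. No regiochemical question arises because 1 is C2-symmetric, and there is no endo/exo diastereomerism because both dienophile carbons stay sp2. The selectivity required is therefore enantioselectivity alone, together with survival of the two bis-allylic acetates, which the low temperature, the buffered cold quench and the immediate use of crude 3 are meant to secure. The excess of 2 keeps the catalyst on the alkynoate and away from the acetate carbonyls of 1.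

Step 2
Reactants: 3 methyl (3S,6R)-3,6-diacetoxycyclohexa-1,4-diene-1-carboxylate
Product: 4 methyl (3R,4R,5S,6S)-3,6-diacetoxy-4,5-dihydroxycyclohex-1-ene-1-carboxylate
Conditions: OsO4 (2 mol%), NMO (1.2 equiv), acetone/H2O 5:1, 0 °C; aq. NaHSO3
Reagents that add atoms: osmium tetroxide, O=[Os](=O)(=O)=O (catalytic carrier of the two oxygens); N-methylmorpholine N-oxide, C[N+]1([O-])CCOCC1; water, O
Why: Catalytic syn-dihydroxylation with OsO4 and NMO as reoxidant; the electrophilic oxidant should take the isolated C4=C5 alkene in preference to the ester-conjugated, trisubstituted C1=C2. Addition from the face opposite the two cis allylic acetates (steric shielding and the usual anti preference to allylic oxygen) sets C4 and C5 cis to each other and trans to C3 and C6; this site and face selectivity is well precedented for cyclohexenes flanked by two cis allylic acyloxy groups.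

Step 3
Reactants: 4 methyl (3R,4R,5S,6S)-3,6-diacetoxy-4,5-dihydroxycyclohex-1-ene-1-carboxylate
Product: 5 methyl (3R,4S,5R,6S)-3,6-diacetoxy-4,5-(isopropylidenedioxy)cyclohex-1-ene-1-carboxylate
Conditions: Me2C(OMe)2, PPTS (cat.), acetone, rt
Reagents that add atoms: 2,2-dimethoxypropane, COC(C)(C)OC
Why: Acid-catalysed transacetalisation of a cis-1,2-diol to its acetonide; it ties O4 and O5 together, stops acetyl migration onto them and shields them through the reduction and the O7 acylation. No stereocentre is touched.

Step 4
Reactants: 5 methyl (3R,4S,5R,6S)-3,6-diacetoxy-4,5-(isopropylidenedioxy)cyclohex-1-ene-1-carboxylate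
Product: 6 (3R,4S,5R,6S)-1-(hydroxymethyl)-4,5-(isopropylidenedioxy)cyclohex-1-ene-3,6-diol
Conditions: iBu2AlH (8 equiv), CH2Cl2, −78 → 0 °C; aq. potassium sodium tartrate
Reagents that add atoms: none
Why: Excess iBu2AlH reduces the enoate in the 1,2 sense to the allylic alcohol and cleaves both acetates reductively in the same operation. The reagent is not basic, so the C6 acetate is not eliminated through an ester enolate, and the acetonide is inert to it.

Step 5
Reactants: 6 (3R,4S,5R,6S)-1-(hydroxymethyl)-4,5-(isopropylidenedioxy)cyclohex-1-ene-3,6-diol; 7 benzoyl chloride
Product: 8 [(3R,4S,5R,6S)-3,6-dihydroxy-4,5-(isopropylidenedioxy)cyclohex-1-en-1-yl]methyl benzoate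
Conditions: 7 (1.05 equiv), 2,4,6-collidine, CH2Cl2, −78 → −20 °C
Reagents that add atoms: none
Why: Selective acylation of a primary alcohol: O7 is far less hindered than the two secondary allylic hydroxyls, each of which sits next to an acetonide carbon. One equivalent of acid chloride with a weak hindered pyridine base at low temperature is a standard way to acylate a primary alcohol beside secondary ones.

Step 6
Reactants: 8 [(3R,4S,5R,6S)-3,6-dihydroxy-4,5-(isopropylidenedioxy)cyclohex-1-en-1-yl]methyl benzoate
Product: 9 [(3R,4S,5R,6S)-3,4,5,6-tetrahydroxycyclohex-1-en-1-yl]methyl benzoate
Conditions: AcOH/H2O 4:1, 45 °C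
Reagents that add atoms: none
Why: Acid hydrolysis of the isopropylidene acetal; aqueous acetic acid is too weak to ionise the allylic C–O bonds or hydrolyse the benzoate, and without base the benzoate should not migrate.

Step 7
Reactants: 9 [(3R,4S,5R,6S)-3,4,5,6-tetrahydroxycyclohex-1-en-1-yl]methyl benzoate; 10 trimethyl orthobenzoate
Product: 12 [(3R,4S,5R,6S)-5-(benzoyloxy)-3,4,6-trihydroxycyclohex-1-en-1-yl]methyl benzoate, via cyclic 4,5-orthobenzoate 11 (not isolated)
Conditions: 10 (1.2 equiv), CSA (cat.), MeCN, rt; then AcOH/H2O 4:1, rt
Reagents that add atoms: water, O
Why: Orthoester method for monoacylation of a cis-1,2-diol: acid-catalysed exchange with 10 closes the five-membered cyclic orthobenzoate 11 on the cis O4/O5 pair (the trans pairs would need strained trans-fused rings), and mild aqueous acid opens it through the hemi-orthoester to the hydroxy ester with the acyl group on the axial oxygen. With C6–OH pseudoaxial to avoid allylic strain with the C1 substituent, O5 is axial and O4 equatorial, so the benzoate should end on O5; no stereocentre changes.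

Compound list

1 | (1E,3E)-buta-1,3-diene-1,4-diyl diacetate | CC(=O)O/C=C/C=C/OC(C)=O | starting material
2 | methyl propiolate (methyl prop-2-ynoate) | C#CC(=O)OC | starting material
3 | methyl (3S,6R)-3,6-diacetoxycyclohexa-1,4-diene-1-carboxylate (acetates cis) | COC(=O)C1=C[C@@H](OC(C)=O)C=C[C@H]1OC(C)=O | intermediate
4 | methyl (3R,4R,5S,6S)-3,6-diacetoxy-4,5-dihydroxycyclohex-1-ene-1-carboxylate (cis-diol anti to both acetates) | COC(=O)C1=C[C@@H](OC(C)=O)[C@H](O)[C@H](O)[C@H]1OC(C)=O | intermediate
5 | methyl (3R,4S,5R,6S)-3,6-diacetoxy-4,5-(isopropylidenedioxy)cyclohex-1-ene-1-carboxylate | COC(=O)C1=C[C@@H](OC(C)=O)[C@@H]2OC(C)(C)O[C@@H]2[C@H]1OC(C)=O | intermediate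
6 | (3R,4S,5R,6S)-1-(hydroxymethyl)-4,5-(isopropylidenedioxy)cyclohex-1-ene-3,6-diol | OCC1=C[C@@H](O)[C@@H]2OC(C)(C)O[C@@H]2[C@H]1O | intermediate
7 | benzoyl chloride | O=C(Cl)c1ccccc1 | starting material
8 | [(3R,4S,5R,6S)-3,6-dihydroxy-4,5-(isopropylidenedioxy)cyclohex-1-en-1-yl]methyl benzoate | O=C(OCC1=C[C@@H](O)[C@@H]2OC(C)(C)O[C@@H]2[C@H]1O)c1ccccc1 | intermediate
9 | [(3R,4S,5R,6S)-3,4,5,6-tetrahydroxycyclohex-1-en-1-yl]methyl benzoate | O=C(OCC1=C[C@@H](O)[C@H](O)[C@H](O)[C@H]1O)c1ccccc1 | intermediate
10 | trimethyl orthobenzoate | COC(OC)(OC)c1ccccc1 | starting material
11 | cyclic 4,5-O-(α-methoxybenzylidene) orthoester of 9 (2-methoxy-2-phenyl-1,3-dioxolane on O4/O5, both epimers at the orthoester carbon) | O=C(OCC1=C[C@@H](O)[C@@H]2OC(OC)(c3ccccc3)O[C@@H]2[C@H]1O)c1ccccc1 | intermediate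
12 | [(3R,4S,5R,6S)-5-(benzoyloxy)-3,4,6-trihydroxycyclohex-1-en-1-yl]methyl benzoate | O=C(OCC1=C[C@@H](O)[C@H](O)[C@H](OC(=O)c2ccccc2)[C@H]1O)c1ccccc1 | target

Total step count: 7. Longest linear sequence: 7 steps (1 and 2 to 12).

Steps least certain to work

**Step 1 (key step, proposed new method).** Three things can go wrong.
- Too little rate: the weakly donating diacyloxy diene may not react with the alkynoate at the low temperature the product tolerates.
- Acid-promoted loss of acetic acid: ionisation at a bis-allylic carbon of 3 followed by proton loss gives aromatisation, and the enol acetates of 1 may also decompose on the strong acid.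
- Low enantioselectivity: the catalyst must fix both the open face and the orientation of the diene, and the acetate carbonyls may compete for boron.

Fallback by known chemistry, setting out from 1 and returning at 6:
- 1 is combined without catalyst (neat at the lowest temperature that gives conversion, or under about 10 kbar at ambient temperature) with (1R,2S,5R)-menthyl propiolate F1, made from propiolic acid and (−)-menthol by acid-catalysed esterification. The uncatalysed cycloaddition of 1 with acetylenic esters is an established reaction type and involves no acid.
- It should give, without useful selectivity, the menthyl (3S,6R)-adduct F2 and the menthyl (3R,6S)-adduct F3.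
- The mixture is osmylated as in step 2 to the menthyl ester diol F4 (from F2) and the diastereomeric diol F5 (from F3), and protected as in step 3 to the menthyl ester acetonide F6 and the diastereomeric acetonide F7.
- F6 and F7 are diastereomers and are separated by crystallisation or chromatography. F6 is reduced with iBu2AlH as in step 4 to 6, with recovery of menthol.
- The price is half the material and the need to assign F6.

**Step 2.** The risks are loss of acetic acid from 3 with aromatisation before osmylation is complete (the amine formed from NMO is a base), acetyl migration onto the new hydroxyls, and over-oxidation at C1=C2. Fallback, from 3 back to 4: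
- Crude 3 in CH2Cl2 is trapped at −78 °C with stoichiometric OsO4 and TMEDA, a combination that osmylates alkenes within minutes at that temperature.
- The product, the TMEDA-chelated cyclic osmate ester F8 (hexavalent osmium), is robust and can be purified.
- It is then cleaved reductively with aqueous NaHSO3 to 4.
- This replaces a slow catalytic turnover near 0 °C by a cold stoichiometric capture followed by a separate release.

**Step 7.** The risks are opening of the orthoester with the wrong regiochemistry (ester on O4) if the reacting conformer is not the one assumed, orthoester formation on a trans pair, and acyl migration during isolation. Fallback, from 9 to 12: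
- 9 is heated with Bu2SnO in MeOH to give the 4,5-O-dibutylstannylene acetal F9, which is treated with 7 (1 equiv) at 0 °C.
- Stannylene acetals of cis-diols are acylated on the equatorial oxygen, the opposite of the orthoester opening.
- If the orthoester route shows that O4 is the axial oxygen, this method delivers the O5 benzoate.

**Step 5.** The risks are over-acylation at O3 or O6 and base-induced migration of the benzoate from O7 to O6. Fallback, from 6 to 8:
- Mitsunobu esterification with benzoic acid (PPh3, diisopropyl azodicarboxylate, THF, 0 °C).
- Here the alcohol is the electrophile, and selectivity rests on the faster SN2 displacement at the primary carbon C7, not on hydroxyl nucleophilicity.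
- This fallback makes no new compound (F0).

Further compounds

F1 | step 1 | (1R,2S,5R)-menthyl propiolate | CC(C)[C@@H]1CC[C@@H](C)C[C@H]1OC(=O)C#C
F2 | step 1 | (1R,2S,5R)-menthyl (3S,6R)-3,6-diacetoxycyclohexa-1,4-diene-1-carboxylate | CC(C)[C@@H]1CC[C@@H](C)C[C@H]1OC(=O)C1=C[C@@H](OC(C)=O)C=C[C@H]1OC(C)=O
F3 | step 1 | (1R,2S,5R)-menthyl (3R,6S)-3,6-diacetoxycyclohexa-1,4-diene-1-carboxylate | CC(C)[C@@H]1CC[C@@H](C)C[C@H]1OC(=O)C1=C[C@H](OC(C)=O)C=C[C@@H]1OC(C)=O
F4 | step 1 | (1R,2S,5R)-menthyl (3R,4R,5S,6S)-3,6-diacetoxy-4,5-dihydroxycyclohex-1-ene-1-carboxylate | CC(C)[C@@H]1CC[C@@H](C)C[C@H]1OC(=O)C1=C[C@@H](OC(C)=O)[C@H](O)[C@H](O)[C@H]1OC(C)=O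
F5 | step 1 | (1R,2S,5R)-menthyl (3S,4S,5R,6R)-3,6-diacetoxy-4,5-dihydroxycyclohex-1-ene-1-carboxylate | CC(C)[C@@H]1CC[C@@H](C)C[C@H]1OC(=O)C1=C[C@H](OC(C)=O)[C@@H](O)[C@@H](O)[C@@H]1OC(C)=O
F6 | step 1 | (1R,2S,5R)-menthyl (3R,4S,5R,6S)-3,6-diacetoxy-4,5-(isopropylidenedioxy)cyclohex-1-ene-1-carboxylate | CC(C)[C@@H]1CC[C@@H](C)C[C@H]1OC(=O)C1=C[C@@H](OC(C)=O)[C@@H]2OC(C)(C)O[C@@H]2[C@H]1OC(C)=O
F7 | step 1 | (1R,2S,5R)-menthyl (3S,4R,5S,6R)-3,6-diacetoxy-4,5-(isopropylidenedioxy)cyclohex-1-ene-1-carboxylate | CC(C)[C@@H]1CC[C@@H](C)C[C@H]1OC(=O)C1=C[C@H](OC(C)=O)[C@H]2OC(C)(C)O[C@H]2[C@@H]1OC(C)=O
F8 | step 2 | cyclic 4,5-osmate ester of 4 (dioxo-osmium glycolate, hexavalent osmium) with chelating TMEDA | COC(=O)C1=C[C@@H](OC(C)=O)[C@@H]2O[Os](=O)(=O)O[C@@H]2[C@H]1OC(C)=O.CN(C)CCN(C)C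
F9 | step 7 | 4,5-O-dibutylstannylene acetal of 9 | O=C(OCC1=C[C@@H](O)[C@@H]2O[Sn](CCCC)(CCCC)O[C@@H]2[C@H]1O)c1ccccc1
F0 | step 5 | none | none
A1 | alternative 1 | L-mannose (pyranose form) | OC[C@@H]1OC(O)[C@H](O)[C@H](O)[C@H]1O
A2 | alternative 1 | methyl 3-O-benzoyl-6-deoxy-2,4-bis-O-(4-methoxybenzyl)-L-lyxo-hex-5-enopyranoside (either anomer) | C=C1OC(OC)[C@H](OCc2ccc(OC)cc2)[C@H](OC(=O)c2ccccc2)[C@H]1OCc1ccc(OC)cc1
A3 | alternative 1 | 5-benzoyloxy-3-hydroxy-4,6-bis(4-methoxybenzyloxy)cyclohexan-1-one (target numbering, configuration at C3 to C6 as in the target) | O=C1C[C@@H](O)[C@H](OCc2ccc(OC)cc2)[C@H](OC(=O)c2ccccc2)[C@H]1OCc1ccc(OC)cc1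
A4 | alternative 2 | (−)-shikimic acid, (3R,4S,5R)-3,4,5-trihydroxycyclohex-1-ene-1-carboxylic acid | OC(=O)C1=C[C@@H](O)[C@@H](O)[C@H](O)C1
A5 | alternative 2 | [(4S,5R)-4,5-(isopropylidenedioxy)cyclohexa-1(6),2-dien-1-yl]methyl benzoate (target numbering) | O=C(OCC1=C[C@H]2OC(C)(C)O[C@H]2C=C1)c1ccccc1
A6 | alternative 2 | [5,6-(isopropylidenedioxy)-2,3-dioxabicyclo[2.2.2]oct-7-en-7-yl]methyl benzoate (C3,C6-endoperoxide anti to the acetonide) | O=C(OCC1=C[C@@H]2[C@@H]3OC(C)(C)O[C@@H]3[C@H]1OO2)c1ccccc1
A7 | alternative 3 | cyclopentene with C1 (CH2OTBS)=C3, 4,5-acetonide and C6 OTBS (target numbering, C2 absent) | CC(C)(C)[Si](C)(C)OCC1=C[C@@H]2OC(C)(C)O[C@@H]2[C@H]1O[Si](C)(C)C(C)(C)C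
A8 | alternative 3 | 6,6-dibromobicyclo[3.1.0]hexane from A7 (CBr2 bridging C1 and C3, anti to the acetonide) | CC(C)(C)[Si](C)(C)OC[C@]12C(Br)(Br)[C@H]1[C@@H]3OC(C)(C)O[C@@H]3[C@H]2O[Si](C)(C)C(C)(C)C
A9 | alternative 3 | 2-bromocyclohex-2-en-1-ol (target numbering: C3 alcohol, C2 bromide, 4,5-acetonide, C6 and C7 silyl ethers) | CC(C)(C)[Si](C)(C)OCC1=C(Br)[C@@H](O)[C@@H]2OC(C)(C)O[C@@H]2[C@H]1O[Si](C)(C)C(C)(C)C
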